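The route closes ring A and ring B together across C5–C10 and C8–C9. Because C8 and C9 are sp2 carbons of the tetrasubstituted C8=C9 alkene in the target, only the trans ring-fusion centres C5 and quaternary C10 have to be created. A catalytic asymmetric type-1 intramolecular Diels–Alder reaction sets both in one operation while forming both rings. Its precursor is an acyclic, geometrically pure (2E,8E,10E)-trienal: an (E,E)-diene (C5–C8) and an (E)-β-methyl enal (C9=C10) joined by the C1–C4 tether that carries the C4 gem-dimethyl group. The C12–C16 unit and the glyceryl acetate are attached afterwards.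

Key step: step 8

Remark: atom labels follow labdane numbering (ring A = C1–C5 and C10; ring B = C5–C10; C11–C16 side chain; C17 on C8; C20 on C10). The hindered tetrasubstituted C8=C9 bond is assumed inert to H2 over Pd/C at 1 atm.

Step 1
Reactants: 1 isobutyronitrile; 2 1-bromo-3-chloropropane
Product: 3 5-chloro-2,2-dimethylpentanenitrile
Conditions: LiN(i-Pr)2, THF, −78 °C; then 2, −78 °C → rt
Reagents that add atoms: none
Why: SN2 alkylation of the lithiated nitrile takes place only at the C–Br bond, the far better leaving group, and creates the quaternary C4 with the C1–C3 tether attached.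

Step 2
Reactants: 3 5-chloro-2,2-dimethylpentanenitrile
Product: 5 5-chloro-2,2-dimethylpentanal, via iminoalane 4 (not isolated)
Conditions: i-Bu2AlH (1.2 equiv), CH2Cl2, −78 °C; then 1 M HCl, 0 °C
Reagents that add atoms: water, O
Why: Hydride reduction of a nitrile with i-Bu2AlH stops at the N-aluminated aldimine, which is hydrolysed to the aldehyde on acidic work-up, so over-reduction is excluded and the alkyl chloride is untouched.

Step 3
Reactants: 5 5-chloro-2,2-dimethylpentanal
Product: 6 (1E)-6-chloro-1-iodo-3,3-dimethylhex-1-ene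
Conditions: CrCl2 (6 equiv), CHI3 (2 equiv), THF, 0 °C → rt
Reagents that add atoms: iodoform, IC(I)I
Why: Takai iodo-olefination of a non-enolisable α-quaternary aldehyde with the geminal dichromium species from iodoform and divalent chromium should give the (E)-alkenyl iodide (future C5=C6) under steric control.

Step 4
Reactants: 6 (1E)-6-chloro-1-iodo-3,3-dimethylhex-1-ene; 7 [(1E)-prop-1-en-1-yl]boronic acid
Product: 8 (2E,4E)-9-chloro-6,6-dimethylnona-2,4-diene
Conditions: Pd(PPh3)4 (5 mol %), K2CO3 (2 M aq), THF, 60 °C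
Reagents that add atoms: none
Why: Suzuki–Miyaura coupling proceeds with retention at both alkenyl partners, so the (E,E)-geometry of the C5=C6–C7=C8 diene is fixed by the two (E)-configured reagents, and the primary alkyl chloride does not enter oxidative addition.

Step 5
Reactants: 8 (2E,4E)-9-chloro-6,6-dimethylnona-2,4-diene
Product: 9 (7E,9E)-6,6-dimethylundeca-7,9-dien-1-yne
Conditions: LiC≡CH·H2NCH2CH2NH2 (1.5 equiv), DMSO, rt
Reagents that add atoms: lithium acetylide ethylenediamine complex, [Li+].[C-]#C.NCCN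
Why: SN2 alkylation of lithium acetylide by the unhindered primary chloride in DMSO installs C9 and C10 as a terminal alkyne, and the acetylide is too weak a base to disturb the diene.

Step 6
Reactants: 9 (7E,9E)-6,6-dimethylundeca-7,9-dien-1-yne
Product: 12 (2E,8E,10E)-3,7,7-trimethyldodeca-2,8,10-trien-1-ol, via alkenylalane 10 (not isolated), via lithium alanate 11 (not isolated)
Conditions: AlMe3 (2.5 equiv), Cp2ZrCl2 (0.25 equiv), CH2Cl2, 0 °C → rt; n-BuLi, THF, −78 °C; (CH2O)n, −78 °C → rt; 1 M HCl
Reagents that add atoms: trimethylaluminium, C[Al](C)C; formaldehyde (as paraformaldehyde), C=O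
Why: Negishi zirconium-catalysed methylalumination adds methyl and aluminium syn across the terminal alkyne with methyl on the internal carbon, and the alkenyl group of the alanate adds to formaldehyde with retention, which fixes the (E)-C9=C10 geometry; internal conjugated dienes are tolerated in this carbometalation.

Step 7
Reactants: 12 (2E,8E,10E)-3,7,7-trimethyldodeca-2,8,10-trien-1-ol
Product: 13 (2E,8E,10E)-3,7,7-trimethyldodeca-2,8,10-trienal
Conditions: MnO2 (activated, 15 equiv), CH2Cl2, rt
Reagents that add atoms: none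
Why: Allylic oxidation with MnO2 stops at the enal under neutral heterogeneous conditions and should neither isomerise the trisubstituted C9=C10 bond nor touch the diene.

Step 8
Reactants: 13 (2E,8E,10E)-3,7,7-trimethyldodeca-2,8,10-trienal
Product: 14 (1R,2R,4aR,8aR)-2,5,5,8a-tetramethyl-1,2,4a,5,6,7,8,8a-octahydronaphthalene-1-carbaldehyde
Conditions: (S)-tetrahydro-1-(2-methylphenyl)-3,3-diphenyl-1H,3H-pyrrolo[1,2-c][1,3,2]oxazaborole (20 mol %), Tf2NH (17 mol %), CH2Cl2, −40 → 0 °C
Reagents that add atoms: none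
Why: Proposed new method: the N-protonated oxazaborolidine binds the formyl oxygen syn to the formyl hydrogen (formyl C–H···O contact to the ring oxygen), lowers the LUMO of the s-trans (E)-enal and should induce a concerted, asynchronous [4+2] in which C5–C10 forms ahead of C8–C9; the closest known reaction type is the oxazaborolidinium-catalysed enantioselective type-1 intramolecular Diels–Alder reaction of terminally activated trienals, not yet shown for a β,β-disubstituted enal that creates a quaternary fusion carbon, while thermal and achiral Lewis-acid cases that set an angular methyl group are known. Ring B closes as the cyclohexene of the cycloaddition itself (bonds C5–C10 and C8–C9), and ring A closes in the same event as the six-membered ring spanned by the C1–C4 tether across C5–C10, the tether folding as a chair. C10 and C5 take their absolute configuration from the catalyst, whose phenyl group should cover the C9-Si/C10-Re face so that the diene adds to the C9-Re/C10-Si face, and C5 is placed trans to the C10 methyl group because the formyl group reacts endo and, being trans to the tether in the (E)-enal, keeps the tether exo. C9 follows from suprafacial addition to the (E)-enal (formyl cis to the C10 methyl) and C8 from the (E)-C7=C8 geometry in the endo mode (methyl cis to formyl), and both are erased in step 10. The step needs endo and facial selectivity, which are supported by the geometrically pure (E)-enal held s-trans by its β-methyl group, by the (E,E)-diene that can reach the s-cis conformer, and by the C4 gem-dimethyl group that favours the folded, reactive conformer.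

Step 9
Reactants: 14 (1R,2R,4aR,8aR)-2,5,5,8a-tetramethyl-1,2,4a,5,6,7,8,8a-octahydronaphthalene-1-carbaldehyde
Product: 15 (1R,2R,4aR,8aR)-2,5,5,8a-tetramethyldecahydronaphthalene-1-carbaldehyde
Conditions: H2 (1 atm), 10 % Pd/C, EtOAc, rt
Reagents that add atoms: none
Why: Heterogeneous catalytic hydrogenation saturates the cis-disubstituted C6=C7 bond, while the hindered aldehyde is not reduced under neutral conditions at 1 atm.

Step 10
Reactants: 15 (1R,2R,4aR,8aR)-2,5,5,8a-tetramethyldecahydronaphthalene-1-carbaldehyde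
Product: 18 (4aR,8aR)-2,5,5,8a-tetramethyl-3,4,4a,5,6,7,8,8a-octahydronaphthalene-1-carbaldehyde, via selenide 16 (not isolated), via selenoxide 17 (not isolated)
Conditions: PhSeCl (1.1 equiv), EtOAc, rt; then H2O2 (30 % aq), pyridine, CH2Cl2, 0 °C → rt
Reagents that add atoms: none
Why: α-Selenenylation of the aldehyde through its enol followed by selenoxide syn-elimination should work because selenium enters C9 axially, on the face opposite the axial C8 and C10 methyl groups and therefore cis to H-8, the only β-hydrogen, so that elimination can only give the conjugated C8=C9 enal and erases the C8 and C9 centres.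

Step 11
Reactants: 19 (3R)-5-methoxy-3-methyl-5-oxopentanoic acid (methyl hydrogen (R)-3-methylglutarate)
Product: 20 methyl (3S)-4-iodo-3-methylbutanoate
Conditions: PhI(OAc)2 (1.1 equiv), I2 (1.0 equiv), cyclohexane, hν (tungsten lamp), reflux
Reagents that add atoms: iodine, II
Why: Suárez iododecarboxylation (a radical Hunsdiecker-type reaction) turns the free carboxyl arm into the primary iodide C12 while the ester arm and the C13 centre, which is not at the radical site, stay untouched; the descriptor changes to S only through the priority rules.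

Step 12
Reactants: 20 methyl (3S)-4-iodo-3-methylbutanoate
Product: 21 [(2S)-4-methoxy-2-methyl-4-oxobutyl](triphenyl)phosphonium iodide
Conditions: PPh3 (1.1 equiv), MeCN, reflux
Reagents that add atoms: triphenylphosphine, c1ccc(cc1)P(c1ccccc1)c1ccccc1
Why: SN2 quaternisation of triphenylphosphine by the primary iodide gives the Wittig salt without affecting C13.

Step 13
Reactants: 18 (4aR,8aR)-2,5,5,8a-tetramethyl-3,4,4a,5,6,7,8,8a-octahydronaphthalene-1-carbaldehyde; 21 [(2S)-4-methoxy-2-methyl-4-oxobutyl](triphenyl)phosphonium iodide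
Product: 23 methyl (3S,4Z)-3-methyl-5-[(4aR,8aR)-2,5,5,8a-tetramethyl-3,4,4a,5,6,7,8,8a-octahydronaphthalen-1-yl]pent-4-enoate, via ylide 22 (not isolated)
Conditions: 21, NaN(SiMe3)2 (1.0 equiv), THF, −78 → 0 °C; then 18, −78 °C → rt
Reagents that add atoms: none
Why: Wittig olefination of the β-cyclocitral-like enal with the non-stabilised ylide forms C11=C12 by 1,2-addition; the expected Z geometry is irrelevant because the bond is reduced next, and the non-acidic C13 centre is retained.

Step 14
Reactants: 23 methyl (3S,4Z)-3-methyl-5-[(4aR,8aR)-2,5,5,8a-tetramethyl-3,4,4a,5,6,7,8,8a-octahydronaphthalen-1-yl]pent-4-enoate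
Product: 24 methyl (3R)-3-methyl-5-[(4aR,8aR)-2,5,5,8a-tetramethyl-3,4,4a,5,6,7,8,8a-octahydronaphthalen-1-yl]pentanoate
Conditions: TsNHNH2 (excess, in portions), NaOAc, DME/H2O, reflux
Reagents that add atoms: none
Why: Diimide reduction delivers H2 in a concerted syn fashion to the disubstituted C11=C12 bond and is unreactive towards the tetrasubstituted C8=C9 bond, and no metal hydride is present that could move the ring double bond.

Step 15
Reactants: 24 methyl (3R)-3-methyl-5-[(4aR,8aR)-2,5,5,8a-tetramethyl-3,4,4a,5,6,7,8,8a-octahydronaphthalen-1-yl]pentanoate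
Product: 25 (3R)-3-methyl-5-[(4aR,8aR)-2,5,5,8a-tetramethyl-3,4,4a,5,6,7,8,8a-octahydronaphthalen-1-yl]pentanoic acid
Conditions: LiOH, THF/MeOH/H2O, 40 °C; then 1 M HCl
Reagents that add atoms: lithium hydroxide, [Li+].[OH-]
Why: Saponification of the unhindered methyl ester cannot epimerise C13, which is β to the carboxyl group.

Step 16
Reactants: 26 (2R)-3-(benzyloxy)propane-1,2-diol
Product: 27 (2S)-3-(benzyloxy)-2-hydroxypropyl acetate
Conditions: AcCl (1.05 equiv), 2,4,6-collidine, CH2Cl2, −78 °C
Reagents that add atoms: acetyl chloride, CC(Cl)=O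
Why: Kinetically controlled acylation with acetyl chloride and a hindered pyridine base at low temperature selects the primary hydroxyl of the 1,2-diol, and the glycerol stereocentre, taken from the chiral pool, is not touched.

Step 17
Reactants: 25 (3R)-3-methyl-5-[(4aR,8aR)-2,5,5,8a-tetramethyl-3,4,4a,5,6,7,8,8a-octahydronaphthalen-1-yl]pentanoic acid; 27 (2S)-3-(benzyloxy)-2-hydroxypropyl acetate
Product: 28 (2S)-1-(acetyloxy)-3-(benzyloxy)propan-2-yl (3R)-3-methyl-5-[(4aR,8aR)-2,5,5,8a-tetramethyl-3,4,4a,5,6,7,8,8a-octahydronaphthalen-1-yl]pentanoate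
Conditions: DCC, DMAP (cat.), CH2Cl2, 0 °C → rt
Reagents that add atoms: none
Why: Steglich esterification acylates the only free (secondary) hydroxyl under mild conditions, and at 0 °C with catalytic DMAP acetyl migration should not compete.

Step 18
Reactants: 28 (2S)-1-(acetyloxy)-3-(benzyloxy)propan-2-yl (3R)-3-methyl-5-[(4aR,8aR)-2,5,5,8a-tetramethyl-3,4,4a,5,6,7,8,8a-octahydronaphthalen-1-yl]pentanoate
Product: 29 (2S)-1-(acetyloxy)-3-hydroxypropan-2-yl (3R)-3-methyl-5-[(4aR,8aR)-2,5,5,8a-tetramethyl-3,4,4a,5,6,7,8,8a-octahydronaphthalen-1-yl]pentanoate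
Conditions: H2 (1 atm), 10 % Pd/C, EtOAc, rt; chromatography on boric-acid-treated silica
Reagents that add atoms: none
Why: Hydrogenolysis of the primary benzyl ether is neutral, so the 2-acyl group should not migrate to the freed hydroxyl, and the hindered tetrasubstituted C8=C9 bond should not be hydrogenated at 1 atm.

Compound list
1 | isobutyronitrile | CC(C)C#N | starting material
2 | 1-bromo-3-chloropropane | ClCCCBr | starting material
3 | 5-chloro-2,2-dimethylpentanenitrile | N#CC(C)(C)CCCCl | intermediate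
4 | N-(diisobutylalumanyl)-5-chloro-2,2-dimethylpentan-1-imine (iminoalane, formed in the flask in step 2) | CC(C)C[Al](CC(C)C)N=CC(C)(C)CCCCl | intermediate
5 | 5-chloro-2,2-dimethylpentanal | O=CC(C)(C)CCCCl | intermediate
6 | (1E)-6-chloro-1-iodo-3,3-dimethylhex-1-ene | I/C=C/C(C)(C)CCCCl | intermediate
7 | [(1E)-prop-1-en-1-yl]boronic acid | C/C=C/B(O)O | starting material
8 | (2E,4E)-9-chloro-6,6-dimethylnona-2,4-diene | C/C=C/C=C/C(C)(C)CCCCl | intermediate
9 | (7E,9E)-6,6-dimethylundeca-7,9-dien-1-yne | C#CCCCC(C)(C)/C=C/C=C/C | intermediate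
10 | dimethyl[(1E,7E,9E)-2,6,6-trimethylundeca-1,7,9-trien-1-yl]alumane (alkenylalane, formed in the flask in step 6) | C[Al](C)/C=C(\C)CCCC(C)(C)/C=C/C=C/C | intermediate
11 | lithium butyl(dimethyl)[(1E,7E,9E)-2,6,6-trimethylundeca-1,7,9-trien-1-yl]alumanuide (formed in the flask in step 6) | [Li+].CCCC[Al-](C)(C)/C=C(\C)CCCC(C)(C)/C=C/C=C/C | intermediate
12 | (2E,8E,10E)-3,7,7-trimethyldodeca-2,8,10-trien-1-ol | OC/C=C(\C)CCCC(C)(C)/C=C/C=C/C | intermediate
13 | (2E,8E,10E)-3,7,7-trimethyldodeca-2,8,10-trienal | O=C/C=C(\C)CCCC(C)(C)/C=C/C=C/C | intermediate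
14 | (1R,2R,4aR,8aR)-2,5,5,8a-tetramethyl-1,2,4a,5,6,7,8,8a-octahydronaphthalene-1-carbaldehyde (trans-fused, formyl and both neighbouring methyl groups on one face) | O=C[C@@H]1[C@H](C)C=C[C@@H]2C(C)(C)CCC[C@@]12C | intermediate
15 | (1R,2R,4aR,8aR)-2,5,5,8a-tetramethyldecahydronaphthalene-1-carbaldehyde | O=C[C@@H]1[C@H](C)CC[C@@H]2C(C)(C)CCC[C@@]12C | intermediate
16 | (1S,2R,4aR,8aR)-2,5,5,8a-tetramethyl-1-(phenylselanyl)decahydronaphthalene-1-carbaldehyde (selenium cis to H-8; formed in the flask in step 10) | O=C[C@]1([Se]c2ccccc2)[C@H](C)CC[C@@H]2C(C)(C)CCC[C@@]12C | intermediate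
17 | (1S,2R,4aR,8aR)-1-(benzeneseleninyl)-2,5,5,8a-tetramethyldecahydronaphthalene-1-carbaldehyde (either configuration at selenium; formed in the flask in step 10) | O=C[C@]1([Se](=O)c2ccccc2)[C@H](C)CC[C@@H]2C(C)(C)CCC[C@@]12C | intermediate
18 | (4aR,8aR)-2,5,5,8a-tetramethyl-3,4,4a,5,6,7,8,8a-octahydronaphthalene-1-carbaldehyde | O=CC1=C(C)CC[C@@H]2C(C)(C)CCC[C@@]12C | intermediate
19 | (3R)-5-methoxy-3-methyl-5-oxopentanoic acid (methyl hydrogen (R)-3-methylglutarate) | COC(=O)C[C@H](C)CC(=O)O | starting material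
20 | methyl (3S)-4-iodo-3-methylbutanoate | COC(=O)C[C@H](C)CI | intermediate
21 | [(2S)-4-methoxy-2-methyl-4-oxobutyl](triphenyl)phosphonium iodide | COC(=O)C[C@H](C)C[P+](c1ccccc1)(c1ccccc1)c1ccccc1.[I-] | intermediate
22 | methyl (3S)-3-methyl-4-(triphenyl-λ5-phosphanylidene)butanoate (ylide, formed in the flask in step 13) | COC(=O)C[C@H](C)C=P(c1ccccc1)(c1ccccc1)c1ccccc1 | intermediate
23 | methyl (3S,4Z)-3-methyl-5-[(4aR,8aR)-2,5,5,8a-tetramethyl-3,4,4a,5,6,7,8,8a-octahydronaphthalen-1-yl]pent-4-enoate | COC(=O)C[C@H](C)/C=C\C1=C(C)CC[C@@H]2C(C)(C)CCC[C@@]12C | intermediate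
24 | methyl (3R)-3-methyl-5-[(4aR,8aR)-2,5,5,8a-tetramethyl-3,4,4a,5,6,7,8,8a-octahydronaphthalen-1-yl]pentanoate | COC(=O)C[C@H](C)CCC1=C(C)CC[C@@H]2C(C)(C)CCC[C@@]12C | intermediate
25 | (3R)-3-methyl-5-[(4aR,8aR)-2,5,5,8a-tetramethyl-3,4,4a,5,6,7,8,8a-octahydronaphthalen-1-yl]pentanoic acid | OC(=O)C[C@H](C)CCC1=C(C)CC[C@@H]2C(C)(C)CCC[C@@]12C | intermediate
26 | (2R)-3-(benzyloxy)propane-1,2-diol | OC[C@@H](O)COCc1ccccc1 | starting material
27 | (2S)-3-(benzyloxy)-2-hydroxypropyl acetate | CC(=O)OC[C@@H](O)COCc1ccccc1 | intermediate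
28 | (2S)-1-(acetyloxy)-3-(benzyloxy)propan-2-yl (3R)-3-methyl-5-[(4aR,8aR)-2,5,5,8a-tetramethyl-3,4,4a,5,6,7,8,8a-octahydronaphthalen-1-yl]pentanoate | CC(=O)OC[C@H](COCc1ccccc1)OC(=O)C[C@H](C)CCC1=C(C)CC[C@@H]2C(C)(C)CCC[C@@]12C | intermediate
29 | (2S)-1-(acetyloxy)-3-hydroxypropan-2-yl (3R)-3-methyl-5-[(4aR,8aR)-2,5,5,8a-tetramethyl-3,4,4a,5,6,7,8,8a-octahydronaphthalen-1-yl]pentanoate | CC(=O)OC[C@H](CO)OC(=O)C[C@H](C)CCC1=C(C)CC[C@@H]2C(C)(C)CCC[C@@]12C | target

Total step count: 18.
Longest linear sequence: 15 steps (steps 1–10, 13, 14, 15, 17, 18). Steps 11–12 and step 16 prepare the two side fragments.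

Steps most likely to fail

Step 8. The β,β-disubstituted enal may be too poor a dienophile under the chiral Lewis acid, it may equilibrate to the (Z)-isomer before cyclising, or the endo preference and the shielding of one enal face may be incomplete. If the sense of induction turned out opposite, the mirror-image catalyst would be used. The fallback replaces catalyst control by a covalently bound auxiliary in a known reaction type, the Me2AlCl-promoted intramolecular Diels–Alder reaction of triene N-acyl oxazolidinones. It sets out from 13 and returns at 14. Chlorite oxidation of 13 (NaClO2, NaH2PO4, 2-methylbut-2-ene, t-BuOH/H2O) should give (2E,8E,10E)-3,7,7-trimethyldodeca-2,8,10-trienoic acid F1. Pivaloyl chloride and Et3N convert it into the mixed anhydride 2,2-dimethylpropanoic (2E,8E,10E)-3,7,7-trimethyldodeca-2,8,10-trienoic anhydride F2. This acylates lithiated (4R)-4-benzyl-1,3-oxazolidin-2-one to give (4R)-4-benzyl-3-[(2E,8E,10E)-3,7,7-trimethyldodeca-2,8,10-trienoyl]-1,3-oxazolidin-2-one F3. With Me2AlCl (1.4 equiv, CH2Cl2, −30 °C) the chelated s-cis imide, whose benzyl group covers the C9-Si face, should cyclise through the carbonyl-endo mode to (4R)-4-benzyl-3-{[(1R,2R,4aR,8aR)-2,5,5,8a-tetramethyl-1,2,4a,5,6,7,8,8a-octahydronaphthalen-1-yl]carbonyl}-1,3-oxazolidin-2-one F4. LiBH4 (THF/MeOH, 0 °C) releases the auxiliary and gives [(1R,2R,4aR,8aR)-2,5,5,8a-tetramethyl-1,2,4a,5,6,7,8,8a-octahydronaphthalen-1-yl]methanol F5. Dess–Martin oxidation then gives 14.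

Step 10. Enolisation of the hindered aldehyde may be slow, or selenium may be delivered to the face that is not cis to H-8, in which case the selenoxide has no hydrogen for syn-elimination. The fallback is a Saegusa–Ito dehydrogenation, which sets out from 15 and returns at 18. TBSOTf and Et3N in CH2Cl2 convert 15 into the silyl enol ether tert-butyl(dimethyl){[(2R,4aR,8aR)-2,5,5,8a-tetramethyloctahydronaphthalen-1(2H)-ylidene]methoxy}silane F6. Pd(OAc)2 in MeCN then gives 18. The palladium enolate can change face through its oxygen-bound form, so the palladium-on-carbon isomer needed for syn β-hydride elimination with H-8 is always accessible.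

Step 13. Addition of the branched ylide to the formyl group of 18, which is flanked by the quaternary C10 and the substituted C8, may be slow, leaving time for ylide decomposition or condensation at the ester. The fallback reverses the polarity and forms C11–C12 by sulfone alkylation. It sets out from 18 and 20 and returns at 25, so steps 14 and 15 are no longer needed. NaBH4 with CeCl3·7H2O in MeOH reduces 18 to [(4aR,8aR)-2,5,5,8a-tetramethyl-3,4,4a,5,6,7,8,8a-octahydronaphthalen-1-yl]methanol F7. PBr3 and pyridine in Et2O at −10 °C give (4aR,8aR)-1-(bromomethyl)-2,5,5,8a-tetramethyl-3,4,4a,5,6,7,8,8a-octahydronaphthalene F8. In parallel, 20 and PhSO2Na in DMF give methyl (3S)-4-(benzenesulfonyl)-3-methylbutanoate F9, and LiOH hydrolyses it to (3S)-4-(benzenesulfonyl)-3-methylbutanoic acid F10. The dianion of F10 (n-BuLi, 2.1 equiv, THF, −78 °C) is alkylated at the sulfonyl-bearing carbon by the allylic bromide F8 to give (3S,4RS)-4-(benzenesulfonyl)-3-methyl-5-[(4aR,8aR)-2,5,5,8a-tetramethyl-3,4,4a,5,6,7,8,8a-octahydronaphthalen-1-yl]pentanoic acid F11. Sodium amalgam (Na2HPO4, MeOH, −20 °C) removes the sulfonyl group and gives 25.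

Further compounds
F1 | step 8 | (2E,8E,10E)-3,7,7-trimethyldodeca-2,8,10-trienoic acid | OC(=O)/C=C(\C)CCCC(C)(C)/C=C/C=C/C
F2 | step 8 | 2,2-dimethylpropanoic (2E,8E,10E)-3,7,7-trimethyldodeca-2,8,10-trienoic anhydride | CC(C)(C)C(=O)OC(=O)/C=C(\C)CCCC(C)(C)/C=C/C=C/C
F3 | step 8 | (4R)-4-benzyl-3-[(2E,8E,10E)-3,7,7-trimethyldodeca-2,8,10-trienoyl]-1,3-oxazolidin-2-one | O=C1OC[C@@H](Cc2ccccc2)N1C(=O)/C=C(\C)CCCC(C)(C)/C=C/C=C/C
F4 | step 8 | (4R)-4-benzyl-3-{[(1R,2R,4aR,8aR)-2,5,5,8a-tetramethyl-1,2,4a,5,6,7,8,8a-octahydronaphthalen-1-yl]carbonyl}-1,3-oxazolidin-2-one | O=C1OC[C@@H](Cc2ccccc2)N1C(=O)[C@@H]1[C@H](C)C=C[C@@H]2C(C)(C)CCC[C@@]12C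
F5 | step 8 | [(1R,2R,4aR,8aR)-2,5,5,8a-tetramethyl-1,2,4a,5,6,7,8,8a-octahydronaphthalen-1-yl]methanol | OC[C@@H]1[C@H](C)C=C[C@@H]2C(C)(C)CCC[C@@]12C
F6 | step 10 | tert-butyl(dimethyl){[(2R,4aR,8aR)-2,5,5,8a-tetramethyloctahydronaphthalen-1(2H)-ylidene]methoxy}silane | CC(C)(C)[Si](C)(C)OC=C1[C@H](C)CC[C@@H]2C(C)(C)CCC[C@@]12C
F7 | step 13 | [(4aR,8aR)-2,5,5,8a-tetramethyl-3,4,4a,5,6,7,8,8a-octahydronaphthalen-1-yl]methanol | OCC1=C(C)CC[C@@H]2C(C)(C)CCC[C@@]12C
F8 | step 13 | (4aR,8aR)-1-(bromomethyl)-2,5,5,8a-tetramethyl-3,4,4a,5,6,7,8,8a-octahydronaphthalene | BrCC1=C(C)CC[C@@H]2C(C)(C)CCC[C@@]12C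
F9 | step 13 | methyl (3S)-4-(benzenesulfonyl)-3-methylbutanoate | COC(=O)C[C@H](C)CS(=O)(=O)c1ccccc1
F10 | step 13 | (3S)-4-(benzenesulfonyl)-3-methylbutanoic acid | OC(=O)C[C@H](C)CS(=O)(=O)c1ccccc1
F11 | step 13 | (3S,4RS)-4-(benzenesulfonyl)-3-methyl-5-[(4aR,8aR)-2,5,5,8a-tetramethyl-3,4,4a,5,6,7,8,8a-octahydronaphthalen-1-yl]pentanoic acid | OC(=O)C[C@H](C)C(CC1=C(C)CC[C@@H]2C(C)(C)CCC[C@@]12C)S(=O)(=O)c1ccccc1
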